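## The problem

The target 14 is a compact tetracycle in which a 4,5-dibromopyrrole, an imidazolone, a piperidine and a cyclic guanidine are fused around one carbon, C(N3). This carbon carries the pyrrole nitrogen, the lactam nitrogen N3 and a guanidine nitrogen, and its fourth bond goes to the neighbouring C(OH), a guanidine carbinolamine at the oxidation level of a ketone. These two adjacent, fully substituted carbons are the only stereocentres. The five-membered guanidine ring can only be cis-fused to the piperidine, so each centre fixes the other and the relative configuration takes care of itself. Neither centre exists in a configurationally stable form before the guanidine ring is closed, so the absolute configuration has to be imposed from outside at that moment. Both centres are ionisable (orthoamide-type aminal, carbinolamine), and the two C–Br bonds on the electron-poor pyrrole exclude zerovalent palladium, hydrogenation over palladium, halogen–metal exchange and dissolving metals. The enabling feature is the four-carbon ring segment C(OH)–CH2–CH2–CH2–N3: C(OH) at the ketone level and the NCH2 carbon, before reduction, at the aldehyde level are the two α-carbons of a furan. A furan bound through its C2 to the future C(N3) places its C5 six atoms from the lactam N–H.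

## Retrosynthesis

**14 ⇒ 13.** The exocyclic carbamate bond of the N-Boc tetracycle 13 is cut last. A guanidine that carries one acid-labile acyl group is easier to purify and is much less basic than the free one, which matters for the acid-mediated step before it. The forward step is a plain acidolysis. The protonated guanidinium should discourage ionisation at either stereocentre, and dehydration to an aromatic 2-aminoimidazole is impossible because C(N3) has no hydrogen.

**13 ⇒ 11 + 12.** Both C–N bonds that tie the guanidine to the carbocycle are cut, C(OH)–N and C(N3)–N. This returns the racemic methoxy aminal ketone 11 and N-Boc-guanidine 12. The neighbouring options are to introduce one nitrogen at a time, or to annulate a urea and exchange oxygen for nitrogen afterwards. Both add steps and manipulate a triply heteroatom-substituted carbon more than once. The double cut removes a ring and both stereocentres at once, and it leaves a precursor whose only stereocentre is lost on ionisation. The forward reaction must add a guanidine nitrogen to the ketone, replace methoxide at the aminal carbon with the second nitrogen, and choose one enantiomer while doing so.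

**11 ⇒ 10 ⇒ 9.** No skeletal bond is cut here. The CH2–CH2 unit of 11 is taken back to the cis-alkene of enone 10, and the NCH2 carbon of 10 to the N-acyl hemiaminal of 9. These are the oxidation levels that a furan oxidation delivers, so the two adjustments are the price of the next disconnection. The forward steps need a hydride donor that reduces the hemiaminal carbon and leaves the methoxy aminal alone, and a hydrogenation that leaves the C–Br bonds alone.

**9 ⇒ 8 ⇒ 7 ⇒ 6.** The N3–CH(OH) bond is cut to reveal the cis-keto-enal 8. Its 1,4-dicarbonyl pattern is folded back, through endoperoxide 7, into the furan of the bicyclic methoxy aminal 6. The alternatives are to close the piperidine by C–C bond formation on a chain hung from the aminal carbon, or to oxidise the furan with an electrophilic halogen. The first requires chain building at a carbon bearing three heteroatoms, and the second puts the pyrrole and the acid-labile aminal at risk. Singlet oxygen is neutral and should react only with the electron-rich diene. The simplification is large: 6 has two rings fewer than the target, one inconsequential stereocentre, and its furan holds all four carbons with the correct oxidation pattern. The forward reaction needs chemoselectivity (furan over pyrrole, nitrogen over oxygen closure) and no stereocontrol.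

**6 ⇒ 5 ⇒ 4 ⇒ 3.** The C–OMe bond at the aminal carbon is cut, back to the C–H aminal 3 through acyl amidine 5 and N-chloro lactam 4. The methoxy group is needed twice. It makes the aminal carbon fully substituted, so the pyridinone ring of 9 cannot aromatise, and it is the leaving group for the guanidine annulation. It is put on after the bicycle is closed because ring closure at the aldehyde oxidation level is unambiguous. Assembly at the acid oxidation level would pass through an open-chain isomer of 6 whose ring–chain preference is not known. The forward step must oxidise the one C–H flanked by two nitrogens in the presence of a furan.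

**3 ⇒ 1 + 2.** Both C–N bonds of the aminal carbon are cut, giving 4,5-dibromo-1H-pyrrole-2-carboxamide 1 and furfural 2. The forward step is an acid-catalysed condensation in which the carboxamide and the pyrrole N–H act as a 1,5-dinucleophile.

## Roads not taken

**Alternative 1:** Curtius route to the carbinolamine.
- **Cut:** the C(OH)–N bond is traced to the carboxyl carbon of the quaternary α-silyloxy acid A1, a piperidin-2-one already N-acylated by the dibromopyrrole.
- **Forward key step:** A1 is activated with diphenylphosphoryl azide, rearranged with retention and trapped with ammonia to give urea A2.
- **Merits:** the rearrangement is stereospecific, and A1 can draw its configuration from established enantioselective α-hydroxylation of a β-dicarbonyl lactam. In stereocontrol this road is better than the chosen one, which depends on an unprecedented enantioselective annulation.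
- **Weak points:**
  - The nitrogen sits on a carbon that also bears oxygen, so the rearranged intermediate and A2 are ketone N,O-derivatives held together only by the silyl group.
  - The key step closes no ring.
  - C(N3) still has to be made by dehydrative double addition of the pyrrole N–H and a urea N–H to a hindered imide carbonyl.
  - The urea oxygen must later be exchanged for nitrogen in the presence of the tertiary carbinolamine.
- **Comparison:** the chosen plan sets against the better stereocontrol a much shorter sequence, an intact guanidine introduced in one operation, and both heteroatom-bearing carbons at the right oxidation level from the start.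

**Alternative 2:** ion-paired guanidine annulation as the strategic step.
- **Cut:** C(OH)–N and C(N3)–N.
- **Forward key step:** a Boc-guanidine adds to an α-keto methoxy aminal under a chiral phosphoric acid to give A3, which is the same compound as 13.
- **Merits:** both stereocentres and the last ring are formed in one step from a racemic, ionisable precursor.
- **Weak points:** as a stand-alone plan it leaves the supply of the keto aminal open. The obvious sources need a C–H oxidation at a carbon flanked by two nitrogens and a ketone, or else build the chain on a carbon that already bears three heteroatoms.
- **Comparison:** this is not a rival but the endgame adopted here (step 6), so in enantiocontrol the two plans are exactly equal and share the same risk. What the chosen plan adds is a short, chemoselective origin for the ketone, in which the four-carbon chain and its oxygenation come from one aromatic ring.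

**Alternative 3:** chiral-pool relay with tandem aminal closure.
- **Cut:** C(N3)–N(pyrrole) and C(N3)–N(guanidine) of the deoxy tetracycle A6, back to the guanidino imide A5, which derives from L-ornithine A4.
- **Forward key step:** the pyrrole N–H adds to the imide carbonyl of A5. After activation of the new hydroxyl, the guanidine on the adjacent carbon captures the ionised carbon and closes two rings.
- **Merits:** the absolute configuration is bought, and two rings and the triaminomethane carbon form in one operation. Both points are better than in the chosen plan.
- **Weak points:**
  - The stereocentre of A5 is a C–H next to the carbon that is ionised, so tautomerisation to the enamide would erase it.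
  - A6 lacks the hydroxyl. Introducing it means hydroxylating, with retention, a tertiary C–H next to a guanidine nitrogen in a molecule full of oxidisable nitrogen and an electron-rich heterocycle. No dependable method exists for this.
- **Comparison:** the chosen plan carries the oxygen from the first furan-containing intermediate and needs no late C–H oxidation. It pays for this with catalyst-controlled rather than chiral-pool stereochemistry.

Key step: step 3

## Route

Assumptions: 1, 2 and 12 are treated as catalogue compounds. The target is delivered as the neutral guanidine base, liberated from its trifluoroacetate on bicarbonate work-up. Compound 13 is drawn as its exocyclic NH–Boc tautomer.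

Step 1
Reactants: 1 4,5-dibromo-1H-pyrrole-2-carboxamide; 2 furan-2-carbaldehyde (furfural)
Product: 3 racemic 5,6-dibromo-3-(furan-2-yl)-2,3-dihydro-1H-pyrrolo[1,2-c]imidazol-1-one
Conditions: PPTS (10 mol %), PhMe, reflux, Dean–Stark
Reagents that add atoms: none
Why: Acid-catalysed cyclic aminal formation (N,N-acetalisation): amide and aldehyde give a furyl-stabilised N-acyliminium ion that the adjacent pyrrole N–H captures, as in the formation of imidazolidin-4-ones from α-amino amides and of 2,3-dihydroquinazolin-4(1H)-ones from anthranilamides; azeotropic removal of water drives it, and the new stereocentre is racemic and of no consequence.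

Step 2
Reactants: 3 racemic 5,6-dibromo-3-(furan-2-yl)-2,3-dihydro-1H-pyrrolo[1,2-c]imidazol-1-one
Product: 6 racemic 5,6-dibromo-3-(furan-2-yl)-3-methoxy-2,3-dihydro-1H-pyrrolo[1,2-c]imidazol-1-one, via N-chloro lactam 4 (not isolated), via cyclic N-acyl amidine 5 (not isolated)
Conditions: LiOMe (3 equiv), t-BuOCl (1.1 equiv), THF–MeOH, −78 °C; then AcOH, −78 °C
Reagents that add atoms: lithium methoxide, [Li+].[O-]C
Why: This is the N-chlorination, dehydrochlorination and methoxide-addition sequence used for the 7α-methoxylation of cephalosporin amides: the lactam anion is chlorinated on nitrogen, methoxide removes the C–H flanked by two nitrogens and the furan with loss of chloride, and methoxide adds to the C=N carbon of 5. The cold acidic quench protonates the amidate before it can expel the pyrrolide, thienyl amides tolerate these conditions in the cephalosporin series, and the one-equivalent oxidant at −78 °C should spare the furan.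

Step 3
Reactants: 6 racemic 5,6-dibromo-3-(furan-2-yl)-3-methoxy-2,3-dihydro-1H-pyrrolo[1,2-c]imidazol-1-one
Product: 9 racemic tricyclic enone hemiaminal (fused 6-hydroxy-2-methoxy-2H-pyridin-3(6H)-one; both hemiaminal epimers), via furan endoperoxide 7 (not isolated), via cis-keto-enal 8 (not isolated)
Conditions: O2, rose bengal (C20H2Cl4I4Na2O5, 2 mol %), green LEDs, MeOH–CH2Cl2 (1:1), −78 °C; then Me2S (2 equiv), −78 → 0 °C
Reagents that add atoms: dioxygen, O=O
Why: Singlet oxygen from rose bengal sensitisation adds (4+2) across the furan of 6 to give the 2,3,7-trioxabicyclo[2.2.1]heptene 7. Dimethyl sulfide cleaves the O–O bond and the bicycle collapses to the (Z)-4-oxo-enal 8, whose Z geometry is inherited from the ring. The lactam N–H then adds to the aldehyde in a 6-exo-trig closure to give 9; this is the aza-Achmatowicz rearrangement in its singlet-oxygen form, known for furfuryl amides, carbamates and sulfonamides. One ring and one N–C bond are formed; the hemiaminal carbon is a new stereocentre but arises uncontrolled and is erased in step 4, so no stereocontrol is needed. The furan is the only electron-rich diene, since the pyrrole is N-substituted, acylated and dibrominated. Closure through nitrogen gives a six-membered ring, whereas the amide oxygen could only close an eight-membered one, and any reversible oxygen-closed lactol drains to 9. The aminal carbon has no hydrogen, so 9 cannot tautomerise to a 3-oxidopyridinium species, and the methanol co-solvent keeps the aminal at the methoxy stage.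

Step 4
Reactants: 9 racemic tricyclic enone hemiaminal
Product: 10 racemic tricyclic enone (NCH2 in place of NCH(OH))
Conditions: Et3SiH (3 equiv), TFA (10 equiv), CH2Cl2, −40 → 0 °C
Reagents that add atoms: none
Why: Ionic hydrogenation of an N-acyl hemiaminal through its N-acyliminium ion is the standard way of deoxygenating aza-Achmatowicz products to 1,6-dihydro-2H-pyridin-3-ones. The hemiaminal ionises in preference to the methoxy aminal because a cation at the latter would sit directly on the ketone carbon.

Step 5
Reactants: 10 racemic tricyclic enone
Product: 11 racemic tricyclic methoxy aminal ketone (bridge C(=O)–CH2–CH2–CH2 between aminal carbon and lactam N)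
Conditions: H2 (1 atm), RhCl(PPh3)3 (10 mol %), PhMe, 23 °C
Reagents that add atoms: none
Why: Homogeneous hydrogenation with RhCl(PPh3)3 reduces unhindered cis-disubstituted alkenes, including the alkene of an enone, and does not cleave aryl C–Br bonds as palladium on carbon would; no stereocentre is created.

Step 6
Reactants: 11 racemic tricyclic methoxy aminal ketone; 12 N-Boc-guanidine
Product: 13 N-Boc tetracycle, (R) at the carbinolamine carbon and (S) at the triaminomethane carbon
Conditions: TRIP [3,3'-bis(2,4,6-triisopropylphenyl)-1,1'-binaphthyl-2,2'-diyl hydrogen phosphate] (10 mol %, enantiomer chosen for the drawn configuration of 13), 5 Å MS, PhMe, 40 °C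
Reagents that add atoms: none
Why: Proposed new method: 12 should add reversibly to the electrophilic ketone of 11, and the carbinolamine is then held as a guanidinium phosphate contact ion pair. Proton transfer within that pair to the methoxy group releases methanol (taken up by the sieves), while the second guanidine nitrogen closes the five-membered ring on the N-acyl-stabilised aminal cation (5-exo-tet with SN1 character). The aminal carbon is planar in the cation and ketone addition is reversible, so both enantiomers of 11 can funnel through one chiral ion pair (dynamic kinetic asymmetric transformation). The cis ring fusion fixes the relative configuration and the phosphate the absolute one, with the sense of induction to be established on the first run. The closest known reaction type is the chiral phosphoric acid-catalysed enantioselective formation of cyclic aminals and N,N-acetals through N-acyliminium phosphate ion pairs.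

Step 7
Reactants: 13 N-Boc tetracycle
Product: 14 target, (R) at C(OH) and (S) at C(N3)
Conditions: TFA–CH2Cl2 (1:4), 0 °C; then aq. NaHCO3
Reagents that add atoms: none
Why: Acidolysis of a tert-butyl carbamate on a guanidine is routine; the protonated guanidinium disfavours ionisation at either stereocentre, and the carbinolamine cannot dehydrate to an aromatic ring because C(N3) is fully substituted, so both centres should be retained.

## Compound list

1 | 4,5-dibromo-1H-pyrrole-2-carboxamide | NC(=O)c1cc(Br)c(Br)[nH]1 | starting material
2 | furan-2-carbaldehyde (furfural) | O=Cc1ccco1 | starting material
3 | racemic 5,6-dibromo-3-(furan-2-yl)-2,3-dihydro-1H-pyrrolo[1,2-c]imidazol-1-one | O=C1NC(c2ccco2)n2c1cc(Br)c2Br | intermediate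
4 | racemic 5,6-dibromo-2-chloro-3-(furan-2-yl)-2,3-dihydro-1H-pyrrolo[1,2-c]imidazol-1-one (N-chloro lactam, formed in the flask) | O=C1N(Cl)C(c2ccco2)n2c1cc(Br)c2Br | intermediate
5 | 5,6-dibromo-3-(furan-2-yl)-1H-pyrrolo[1,2-c]imidazol-1-one (cyclic N-acyl amidine, formed in the flask) | O=C1N=C(c2ccco2)n2c1cc(Br)c2Br | intermediate
6 | racemic 5,6-dibromo-3-(furan-2-yl)-3-methoxy-2,3-dihydro-1H-pyrrolo[1,2-c]imidazol-1-one | COC1(c2ccco2)NC(=O)c2cc(Br)c(Br)n12 | intermediate
7 | 5,6-dibromo-3-methoxy-3-(2,3,7-trioxabicyclo[2.2.1]hept-5-en-1-yl)-2,3-dihydro-1H-pyrrolo[1,2-c]imidazol-1-one (furan endoperoxide, formed in the flask) | COC1(C23OOC(O2)C=C3)NC(=O)c2cc(Br)c(Br)n12 | intermediate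
8 | (Z)-4-(5,6-dibromo-3-methoxy-1-oxo-2,3-dihydro-1H-pyrrolo[1,2-c]imidazol-3-yl)-4-oxobut-2-enal (cis-keto-enal, formed in the flask) | COC1(C(=O)/C=C\C=O)NC(=O)c2cc(Br)c(Br)n12 | intermediate
9 | racemic tricyclic enone hemiaminal, both epimers at the carbinol carbon: lactam N and methoxy aminal carbon of the dibromopyrroloimidazolone bridged by C(=O)–CH=CH–CH(OH), with C=O on the aminal carbon and CH(OH) on N | COC12C(=O)C=CC(O)N1C(=O)c1cc(Br)c(Br)n12 | intermediate
10 | racemic tricyclic enone: as 9 with the bridge C(=O)–CH=CH–CH2 | COC12C(=O)C=CCN1C(=O)c1cc(Br)c(Br)n12 | intermediate
11 | racemic tricyclic methoxy aminal ketone: as 10 with the bridge C(=O)–CH2–CH2–CH2 | COC12C(=O)CCCN1C(=O)c1cc(Br)c(Br)n12 | intermediate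
12 | N-Boc-guanidine (tert-butyl carbamimidoylcarbamate) | CC(C)(C)OC(=O)NC(N)=N | starting material
13 | N-Boc tetracycle: former ketone carbon (now C–OH, R) and former methoxy aminal carbon (S) of 11 joined through the two ring nitrogens of a 2-(Boc-amino)imidazoline | CC(C)(C)OC(=O)NC1=N[C@@]2(O)CCCN3C(=O)c4cc(Br)c(Br)n4[C@@]32N1 | intermediate
14 | target: free 2-aminoimidazoline tetracycle, (R) at C(OH), (S) at C(N3) | NC1=N[C@@]2(O)CCCN3C(=O)c4cc(Br)c(Br)n4[C@@]32N1 | target

## Step count and risks

Total steps: 7. Longest linear sequence: 7 (steps 1–7 from 1).

**Step 6 (carries the new-method label).**
- What may go wrong: poor turnover, because the basic guanidine levels the acid to a guanidinium and the aminal ionises slowly; poor facial discrimination by a phosphate that is paired with the nucleophile rather than with the cation; partial erosion of enantiopurity if the first C–N bond forms reversibly.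
- Fallback (known chemistry): from 11, condensation with 12 promoted by achiral diphenyl phosphate (PhMe, 5 Å MS, 60 °C) should give the racemate, that is 13 together with the mirror-image N-Boc tetracycle F1. This combines two established operations, addition of a guanidine to an activated ketone and acid-promoted N-acyliminium substitution. Preparative HPLC on a polysaccharide chiral stationary phase then separates the enantiomers, and the route is rejoined at 13.

**Step 3 (key step).**
- What may go wrong: sluggish closure of the weakly nucleophilic, hindered lactam N–H, leaving the open keto-enal to isomerise to the trans form or to be held as oxygen-closed lactols; fragmentation of the endoperoxide next to the heteroatom-rich quaternary carbon; loss of methanol from the aminal.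
- Fallback: from 6, the two-stage Clauson-Kaas sequence. Br2 in MeOH with Na2CO3 at −40 °C converts the furan into the 2,5-dimethoxy-2,5-dihydrofuran F2, which is isolable. PPTS in wet acetone then unmasks the same keto-enal 8 under conditions that also catalyse nitrogen closure, and the route is rejoined at 9.

**Step 2.**
- What may go wrong: electrophilic chlorination of the furan in competition with N-chlorination; ring opening of the product amidate by expulsion of the pyrrolide before the quench.
- Fallback: from 3, dehydrogenation with DDQ (dioxane, 23 → 60 °C), as used for 2-aryl-2,3-dihydroquinazolin-4(1H)-ones, to give 5 as an isolated compound. Methanol with a trace of PPTS is then added across its C=N bond under non-basic conditions, and the route is rejoined at 6. No new compound is involved.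

**Step 4.**
- What may go wrong: competing ionisation of the methoxy aminal with over-reduction at that carbon; hydride delivery at the γ-carbon instead of the hemiaminal carbon.
- Fallback: from 9, the order is changed and the hydride donor is avoided.
  - Hydrogenation with RhCl(PPh3)3 first gives the saturated hydroxy lactam F3.
  - MsCl and Et3N dehydrate it, through its methanesulfonate F4, to the enamide F5.
  - A second hydrogenation with RhCl(PPh3)3 gives 11, where the route is rejoined; 10 is bypassed.

## Further compounds

F1 | step 6 | mirror-image N-Boc tetracycle, (S) at the carbinolamine carbon and (R) at the triaminomethane carbon | CC(C)(C)OC(=O)NC1=N[C@]2(O)CCCN3C(=O)c4cc(Br)c(Br)n4[C@]32N1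
F2 | step 3 | 5,6-dibromo-3-(2,5-dimethoxy-2,5-dihydrofuran-2-yl)-3-methoxy-2,3-dihydro-1H-pyrrolo[1,2-c]imidazol-1-one (diastereomer mixture) | COC1(C2(OC)OC(OC)C=C2)NC(=O)c2cc(Br)c(Br)n12
F0 | step 2 | none | none
F3 | step 4 | racemic saturated hydroxy lactam: as 9 with the bridge C(=O)–CH2–CH2–CH(OH) (both epimers) | COC12C(=O)CCC(O)N1C(=O)c1cc(Br)c(Br)n12
F4 | step 4 | methanesulfonate of F3 | COC12C(=O)CCC(OS(C)(=O)=O)N1C(=O)c1cc(Br)c(Br)n12
F5 | step 4 | racemic enamide: bridge C(=O)–CH2–CH=CH between aminal carbon and lactam N | COC12C(=O)CC=CN1C(=O)c1cc(Br)c(Br)n12
A1 | alternative 1 | 3-(tert-butyldimethylsilyloxy)-1-(4,5-dibromo-1H-pyrrole-2-carbonyl)-2-oxopiperidine-3-carboxylic acid, single enantiomer | OC(=O)[C@@]1(O[Si](C)(C)C(C)(C)C)CCCN(C(=O)c2cc(Br)c(Br)[nH]2)C1=O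
A2 | alternative 1 | 3-ureido-3-(tert-butyldimethylsilyloxy)-1-(4,5-dibromo-1H-pyrrole-2-carbonyl)piperidin-2-one, single enantiomer | NC(=O)N[C@@]1(O[Si](C)(C)C(C)(C)C)CCCN(C(=O)c2cc(Br)c(Br)[nH]2)C1=O
A3 | alternative 2 | N-Boc derivative of the target (identical with 13) | CC(C)(C)OC(=O)NC1=N[C@@]2(O)CCCN3C(=O)c4cc(Br)c(Br)n4[C@@]32N1
A4 | alternative 3 | L-ornithine | N[C@@H](CCCN)C(=O)O
A5 | alternative 3 | (S)-3-(N'-Boc-guanidino)-1-(4,5-dibromo-1H-pyrrole-2-carbonyl)piperidin-2-one | CC(C)(C)OC(=O)NC(=N)N[C@H]1CCCN(C(=O)c2cc(Br)c(Br)[nH]2)C1=O
A6 | alternative 3 | N-Boc deoxy tetracycle (H in place of OH) | CC(C)(C)OC(=O)NC1=N[C@H]2CCCN3C(=O)c4cc(Br)c(Br)n4[C@@]32N1
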